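**Strategy.** Ring A, the cyclohexadienone, is a β-triketone whose only stereocentre, quaternary C4, sits between the two enolised carbonyl carbons C3 and C5. It is assembled by a formal [4+2] double C-acylation: C4–C5 comes from an α-methyl γ-lactone whose acetal carbon carries a d-menthyloxy group, and C6–C1–C2–C3 with the masked butanoyl group from a 5-methylisoxazole-4-carbonyl chloride. In one flask the planar lactone enolate is acylated anti to the menthyloxy group (C3–C4 bond, stereocentre set) and the isoxazole-methyl carbanion then opens the lactone (C5–C6 bond), expelling menthol and unveiling the aldehyde that becomes the prenyl group. Isoxazole unmasking and methylene bridging to aspidinol finish the route.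

Key step: step 6

Remark: ring A is numbered as in the name of 21 (C1 ring carbonyl, C2 butanoyl-bearing, C3 and C5 enol carbons, C4 quaternary, C6 bridge-bearing); the triketone units are written as the freely interconverting enol tautomers of the given structure; d-menthyl = (1S,2R,5S)-5-methyl-2-(propan-2-yl)cyclohexyl; 1, 4, 5, 16 and (S)-5-[(trityloxy)methyl]dihydrofuran-2(3H)-one are taken as purchasable.

Step 1
Reactants: 1 (5S)-5-(d-menthyloxy)furan-2(5H)-one
Product: 2 (5S)-5-(d-menthyloxy)dihydrofuran-2(3H)-one
Conditions: H2 (1 atm), 10% Pd/C, EtOAc, rt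
Reagents that add atoms: none
Why: Heterogeneous catalytic hydrogenation should saturate only the conjugated ring C=C bond and leave the acetal stereocentre untouched.

Step 2
Reactants: 2 (5S)-5-(d-menthyloxy)dihydrofuran-2(3H)-one
Product: 3 (3RS,5S)-3-methyl-5-(d-menthyloxy)dihydrofuran-2(3H)-one
Conditions: LiN(iPr)2 (1.1 equiv), THF, −78 °C; MeI, −78 to −40 °C
Reagents that add atoms: iodomethane, CI
Why: Lactone enolate alkylation should give the α-methyl lactone as a mixture of C3 epimers, which is acceptable because C3 becomes planar again in step 6.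

Step 3
Reactants: 4 ethyl (E)-3-(pyrrolidin-1-yl)but-2-enoate; 5 1-nitrobutane
Product: 8 ethyl 5-methyl-3-propyl-1,2-oxazole-4-carboxylate, via butanenitrile oxide 6 (not isolated), via pyrrolidinyl isoxazoline 7 (not isolated)
Conditions: POCl3, Et3N, CHCl3, 0 °C to rt; aqueous work-up
Reagents that add atoms: none
Why: Dehydration of the primary nitroalkane gives the nitrile oxide, whose 1,3-dipolar cycloaddition to the enamine places oxygen on the amine-bearing carbon, and loss of pyrrolidine aromatises the adduct (nitrile oxide–enamine isoxazole synthesis).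

Step 4
Reactants: 8 ethyl 5-methyl-3-propyl-1,2-oxazole-4-carboxylate
Product: 9 5-methyl-3-propyl-1,2-oxazole-4-carboxylic acid
Conditions: NaOH, EtOH/H2O, reflux; then aqueous HCl
Reagents that add atoms: sodium hydroxide, [Na+].[OH-]
Why: Ester saponification should be clean because a 3,5-disubstituted isoxazole has no ring C–H through which base could open the ring.

Step 5
Reactants: 9 5-methyl-3-propyl-1,2-oxazole-4-carboxylic acid
Product: 10 5-methyl-3-propyl-1,2-oxazole-4-carbonyl chloride
Conditions: (COCl)2, DMF (cat.), CH2Cl2, 0 °C to rt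
Reagents that add atoms: oxalyl chloride, ClC(=O)C(=O)Cl
Why: Acid chloride formation through Vilsmeier-type activation is routine for heteroaryl carboxylic acids.

Step 6
Reactants: 3 (3RS,5S)-3-methyl-5-(d-menthyloxy)dihydrofuran-2(3H)-one; 10 5-methyl-3-propyl-1,2-oxazole-4-carbonyl chloride
Product: 12 2-[(5R)-6-hydroxy-5-methyl-4-oxo-3-propyl-4,5-dihydro-1,2-benzoxazol-5-yl]acetaldehyde, via acyl lactone 11 (not isolated)
Conditions: 3, LiN(iPr)2 (1.05 equiv), THF, −78 °C; 10 (1.0 equiv), −78 °C; then LiN(SiMe3)2 (2.3 equiv), −78 to −20 °C; then 1 M aqueous HCl/THF, 0 °C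
Reagents that add atoms: none
Why: The lithium enolate of 3, planar and free of E/Z ambiguity because it lies in the five-membered ring, attacks acid chloride 10 through carbon to give 11 (bond C3–C4 of ring A); LiN(SiMe3)2 then removes a proton from the isoxazole 5-methyl group, now vinylogously activated by the new ketone, and this lateral carbanion adds to the lactone carbonyl (bond C5–C6), the tetrahedral intermediate ejecting the ring oxygen as a hemiacetal alkoxide that collapses to the aldehyde and lithium (1S,2R,5S)-mentholate. The closest known reaction types are C-acylation of ester and lactone enolates by acid chlorides (crossed Claisen), lateral lithiation of 5-methylisoxazoles, and Dieckmann-type acyl transfer from a lactone. The six-membered carbocycle closes by 6-(enolendo)-exo-trig attack of the carbanion on the lactone C=O. The quaternary carbon is set in the acylation by 1,3-induction from the acetal centre: the menthyloxy group, pseudoaxial for anomeric reasons, shields one enolate face, so the acyl group should enter trans to it, giving (3S,5S)-11 and hence (5R)-12, and the controlling centre is then destroyed as it becomes the aldehyde carbon. The step needs C- over O-acylation (lithium enolate, acid chloride, THF, low temperature) and acylation before any proton exchange with the isoxazole methyl group (second base added only afterwards); the isoxazole keeps the two flanks of the new ring constitutionally different, so tautomerism cannot symmetrise the quaternary carbon, and the liberated aldehyde is shielded from aldol reactions as the cyclic lithium lactolate formed with the neighbouring enolate oxygen.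

Step 7
Reactants: 12 2-[(5R)-6-hydroxy-5-methyl-4-oxo-3-propyl-4,5-dihydro-1,2-benzoxazol-5-yl]acetaldehyde
Product: 13 (5R)-6-hydroxy-5-methyl-5-(3-methylbut-2-en-1-yl)-3-propyl-1,2-benzoxazol-4(5H)-one
Conditions: iPrPPh3 I (3.5 equiv), n-BuLi (3.4 equiv), THF, 0 °C; then 12, −78 °C to rt
Reagents that add atoms: isopropyltriphenylphosphonium iodide, CC(C)[P+](c1ccccc1)(c1ccccc1)c1ccccc1.[I-], used as its ylide propan-2-ylidenetriphenylphosphorane, CC(C)=P(c1ccccc1)(c1ccccc1)c1ccccc1
Why: Wittig olefination of the aldehyde (or its ring-chain lactol tautomer) should give the prenyl group without alkene geometry to control, the first equivalent of ylide converting the vinylogous acid into an enolate that protects the ring ketone.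

Step 8
Reactants: 13 (5R)-6-hydroxy-5-methyl-5-(3-methylbut-2-en-1-yl)-3-propyl-1,2-benzoxazol-4(5H)-one
Product: 15 (4R)-2-butanoyl-3,5-dihydroxy-4-methyl-4-(3-methylbut-2-en-1-yl)cyclohexa-2,5-dien-1-one, via enaminone 14 (not isolated)
Conditions: Mo(CO)6 (1.2 equiv), MeCN/H2O (9:1), 80 °C; then 2 M aqueous NaOH, EtOH, 70 °C; then 1 M HCl to pH 4, 0 °C
Reagents that add atoms: water, O
Why: Reductive N–O cleavage of the isoxazole by Mo(CO)6 and water gives the vinylogous amide, and its alkaline hydrolysis should free the butanoyl ketone without exposing the prenyl group to hydrogenation or hot acid, while the quaternary carbon cannot epimerise.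

Step 9
Reactants: 16 2-methylbenzene-1,3,5-triol
Product: 17 1-(2,4,6-trihydroxy-3-methylphenyl)butan-1-one
Conditions: butanoyl chloride (1.1 equiv), AlCl3 (3 equiv), PhNO2, 60 °C
Reagents that add atoms: butanoyl chloride, CCCC(=O)Cl
Why: Friedel–Crafts acylation is unambiguous because the two free ring positions of 16 are equivalent and the first acyl group deactivates the ring toward a second.

Step 10
Reactants: 17 1-(2,4,6-trihydroxy-3-methylphenyl)butan-1-one
Product: 18 1-(2,6-dihydroxy-4-methoxy-3-methylphenyl)butan-1-one (aspidinol)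
Conditions: Me2SO4 (1.0 equiv), K2CO3 (1.0 equiv), acetone, rt
Reagents that add atoms: dimethyl sulfate, COS(=O)(=O)OC
Why: Williamson etherification should select the 4-OH para to the ketone, the most acidic hydroxyl and the one not hydrogen-bonded to the carbonyl oxygen.

Step 11
Reactants: 18 1-(2,6-dihydroxy-4-methoxy-3-methylphenyl)butan-1-one
Product: 19 1-{3-[(dimethylamino)methyl]-2,6-dihydroxy-4-methoxy-5-methylphenyl}butan-1-one
Conditions: N,N-dimethylmethyleneiminium iodide (1.05 equiv), CH2Cl2, rt; aqueous NaHCO3 work-up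
Reagents that add atoms: N,N-dimethylmethyleneiminium iodide, C=[N+](C)C.[I-]
Why: Mannich aminomethylation can only occur at the single free aromatic position.

Step 12
Reactants: 15 (4R)-2-butanoyl-3,5-dihydroxy-4-methyl-4-(3-methylbut-2-en-1-yl)cyclohexa-2,5-dien-1-one; 19 1-{3-[(dimethylamino)methyl]-2,6-dihydroxy-4-methoxy-5-methylphenyl}butan-1-one
Product: 21 (4R)-2-butanoyl-6-[(3-butanoyl-2,4-dihydroxy-6-methoxy-5-methylphenyl)methyl]-3,5-dihydroxy-4-methyl-4-(3-methylbut-2-en-1-yl)cyclohexa-2,5-dien-1-one, via quinone methide 20 (not isolated)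
Conditions: 19 (1.1 equiv), 1,4-dioxane, 100 °C, sealed tube
Reagents that add atoms: none
Why: Thermal loss of dimethylamine from the phenolic Mannich base gives the ortho-quinone methide, which the only nucleophilic ring carbon (C6) of vinylogous acid 15 should capture by Michael addition with re-aromatisation, and 19 cannot self-couple because it has no free ring position.

**Compound list**

1 | (5S)-5-{[(1S,2R,5S)-5-methyl-2-(propan-2-yl)cyclohexyl]oxy}furan-2(5H)-one | O=C1C=C[C@@H](O[C@H]2C[C@@H](C)CC[C@@H]2C(C)C)O1 | starting material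
2 | (5S)-5-(d-menthyloxy)dihydrofuran-2(3H)-one | O=C1CC[C@@H](O[C@H]2C[C@@H](C)CC[C@@H]2C(C)C)O1 | intermediate
3 | (3RS,5S)-3-methyl-5-(d-menthyloxy)dihydrofuran-2(3H)-one (C3 epimers) | O=C1C(C)C[C@@H](O[C@H]2C[C@@H](C)CC[C@@H]2C(C)C)O1 | intermediate
4 | ethyl (E)-3-(pyrrolidin-1-yl)but-2-enoate | CCOC(=O)/C=C(/N1CCCC1)C | starting material
5 | 1-nitrobutane | CCCC[N+](=O)[O-] | starting material
6 | butanenitrile oxide | CCCC#[N+][O-] | intermediate
7 | ethyl 5-methyl-3-propyl-5-(pyrrolidin-1-yl)-4,5-dihydro-1,2-oxazole-4-carboxylate (racemic, transient) | CCCC1=NOC(C)(N2CCCC2)C1C(=O)OCC | intermediate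
8 | ethyl 5-methyl-3-propyl-1,2-oxazole-4-carboxylate | CCCc1noc(C)c1C(=O)OCC | intermediate
9 | 5-methyl-3-propyl-1,2-oxazole-4-carboxylic acid | CCCc1noc(C)c1C(=O)O | intermediate
10 | 5-methyl-3-propyl-1,2-oxazole-4-carbonyl chloride | CCCc1noc(C)c1C(=O)Cl | intermediate
11 | (3S,5S)-3-methyl-3-(5-methyl-3-propyl-1,2-oxazole-4-carbonyl)-5-(d-menthyloxy)dihydrofuran-2(3H)-one | O=C1[C@](C)(C(=O)c2c(C)onc2CCC)C[C@@H](O[C@H]3C[C@@H](C)CC[C@@H]3C(C)C)O1 | intermediate
12 | 2-[(5R)-6-hydroxy-5-methyl-4-oxo-3-propyl-4,5-dihydro-1,2-benzoxazol-5-yl]acetaldehyde | CCCc1noc2C=C(O)[C@@](C)(CC=O)C(=O)c12 | intermediate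
13 | (5R)-6-hydroxy-5-methyl-5-(3-methylbut-2-en-1-yl)-3-propyl-1,2-benzoxazol-4(5H)-one | CCCc1noc2C=C(O)[C@@](C)(CC=C(C)C)C(=O)c12 | intermediate
14 | (6R)-2-(1-aminobutylidene)-5-hydroxy-6-methyl-6-(3-methylbut-2-en-1-yl)cyclohex-4-ene-1,3-dione | CCCC(N)=C1C(=O)C=C(O)[C@@](C)(CC=C(C)C)C1=O | intermediate
15 | (4R)-2-butanoyl-3,5-dihydroxy-4-methyl-4-(3-methylbut-2-en-1-yl)cyclohexa-2,5-dien-1-one | CCCC(=O)C1=C(O)[C@](C)(CC=C(C)C)C(O)=CC1=O | intermediate
16 | 2-methylbenzene-1,3,5-triol | Cc1c(O)cc(O)cc1O | starting material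
17 | 1-(2,4,6-trihydroxy-3-methylphenyl)butan-1-one | CCCC(=O)c1c(O)cc(O)c(C)c1O | intermediate
18 | 1-(2,6-dihydroxy-4-methoxy-3-methylphenyl)butan-1-one (aspidinol) | CCCC(=O)c1c(O)cc(OC)c(C)c1O | intermediate
19 | 1-{3-[(dimethylamino)methyl]-2,6-dihydroxy-4-methoxy-5-methylphenyl}butan-1-one | CCCC(=O)c1c(O)c(CN(C)C)c(OC)c(C)c1O | intermediate
20 | 2-butanoyl-3-hydroxy-5-methoxy-4-methyl-6-methylidenecyclohexa-2,4-dien-1-one | C=C1C(=O)C(C(=O)CCC)=C(O)C(C)=C1OC | intermediate
21 | (4R)-2-butanoyl-6-[(3-butanoyl-2,4-dihydroxy-6-methoxy-5-methylphenyl)methyl]-3,5-dihydroxy-4-methyl-4-(3-methylbut-2-en-1-yl)cyclohexa-2,5-dien-1-one | CCCC(=O)C1=C(O)[C@](C)(CC=C(C)C)C(O)=C(Cc2c(O)c(C(=O)CCC)c(O)c(C)c2OC)C1=O | target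

**Count.** Total steps: 12. Longest linear sequence: 7 steps (3, 4, 5, 6, 7, 8, 12).

**Steps most likely to fail**

Step 6. The enolate acylation may show poor facial discrimination or go through oxygen, and the liberated aldehyde may be lost by aldol condensation. The fallback uses a lactone template of well-precedented use for α-quaternary centres and runs stepwise. It sets out from 10 and purchasable (S)-5-[(trityloxy)methyl]dihydrofuran-2(3H)-one and comes back at 12. α-Methylation (LiN(iPr)2, MeI) should give (3RS,5S)-3-methyl-5-[(trityloxy)methyl]dihydrofuran-2(3H)-one F1. Its lithium enolate is acylated with 10 anti to the bulky trityloxymethyl group to give the acyl lactone F2, which is isolated so that any minor diastereomer can be removed. LiN(SiMe3)2 then closes the carbocycle to the secondary alcohol F3. Detritylation (HCO2H, Et2O) should give the diol F4, and NaIO4 cleavage returns aldehyde 12.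

Step 8. Hydrolysis of the vinylogous amide may be sluggish, and prolonged alkali may cause retro-Claisen loss of the butanoyl group. The fallback moves the unmasking ahead of the olefination, so that hot aqueous acid, which the prenyl group would not tolerate, can be used. It sets out from 12 and comes back at 15. Mo(CO)6/H2O should give the enaminone aldehyde F5, 2 M HCl at 80 °C should hydrolyse it to the triketone aldehyde F6, and Wittig olefination with excess propan-2-ylidenetriphenylphosphorane gives 15.

Step 12. The quinone methide may oligomerise, re-add dimethylamine faster than it is captured, or be captured through oxygen. The fallback reverses the roles of the two halves. It sets out from 15 and 18 and comes back at 21. Aminomethylation of 15 at C6 with N,N-dimethylmethyleneiminium iodide should give the Mannich base F7. On heating, this loses dimethylamine to the 6-methylidene trione F8 (not isolated), and Friedel–Crafts-type conjugate addition of the free ring carbon of aspidinol 18 gives 21.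

**Further compounds**

F1 | step 6 | (3RS,5S)-3-methyl-5-[(trityloxy)methyl]dihydrofuran-2(3H)-one | O=C1C(C)C[C@@H](COC(c2ccccc2)(c2ccccc2)c2ccccc2)O1
F2 | step 6 | (3S,5S)-3-methyl-3-(5-methyl-3-propyl-1,2-oxazole-4-carbonyl)-5-[(trityloxy)methyl]dihydrofuran-2(3H)-one | O=C1[C@](C)(C(=O)c2c(C)onc2CCC)C[C@@H](COC(c3ccccc3)(c3ccccc3)c3ccccc3)O1
F3 | step 6 | (5R)-6-hydroxy-5-[(2S)-2-hydroxy-3-(trityloxy)propyl]-5-methyl-3-propyl-1,2-benzoxazol-4(5H)-one | CCCc1noc2C=C(O)[C@@](C)(C[C@H](O)COC(c3ccccc3)(c3ccccc3)c3ccccc3)C(=O)c12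
F4 | step 6 | (5R)-5-[(2S)-2,3-dihydroxypropyl]-6-hydroxy-5-methyl-3-propyl-1,2-benzoxazol-4(5H)-one | CCCc1noc2C=C(O)[C@@](C)(C[C@H](O)CO)C(=O)c12
F5 | step 8 | 2-[(1R)-3-(1-aminobutylidene)-6-hydroxy-1-methyl-2,4-dioxocyclohex-5-en-1-yl]acetaldehyde | CCCC(N)=C1C(=O)C=C(O)[C@@](C)(CC=O)C1=O
F6 | step 8 | 2-[(1R)-3-butanoyl-2,6-dihydroxy-1-methyl-4-oxocyclohexa-2,5-dien-1-yl]acetaldehyde | CCCC(=O)C1=C(O)[C@](C)(CC=O)C(O)=CC1=O
F7 | step 12 | (4R)-2-butanoyl-6-[(dimethylamino)methyl]-3,5-dihydroxy-4-methyl-4-(3-methylbut-2-en-1-yl)cyclohexa-2,5-dien-1-one | CCCC(=O)C1=C(O)[C@](C)(CC=C(C)C)C(O)=C(CN(C)C)C1=O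
F8 | step 12 | (4S)-2-butanoyl-3-hydroxy-4-methyl-4-(3-methylbut-2-en-1-yl)-6-methylidenecyclohex-2-ene-1,5-dione | CCCC(=O)C1=C(O)[C@](C)(CC=C(C)C)C(=O)C(=C)C1=O
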